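- Work out the start split first, then judge each setting against it.

| setting | Saturday's | Sunday's | Friday's |
|---|---|---|---|
| Z | 0.10 M | 0.10 M | 0.10 M |
| D | 0.0600 M | 0.0600 M | 0.0600 M |
| temperature | 45 °C | 70 °C | 20 °C |
| time | 2.0 h | 2.0 h | 2.0 h |

- which flask leads in share of Z.D in all that became Z.D or E or Z.Z.D ("all alike" within 1.5 percentage points) (Saturday's / Sunday's / Friday's / all alike)
- share of Z.D in all that became Z.D or E or Z.Z.D, Saturday's
- share of Z.D in all that became Z.D or E or Z.Z.D, Sunday's
- share of Z.D in all that became Z.D or E or Z.Z.D, Friday's

- percent here means Z units held: one Z2 or Z.Z.D counts as two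
- where a step has two of a species, its rate is k times that concentration squared, and two are used at each turn
- constants are those at 70 °C; use the activation energies and enthalpies for any other temperature

    Z + Z.D → Z.Z.D (k1 = 0.69 L mol⁻¹ min⁻¹, Ea1 = 81.0 kJ mol⁻¹)
    Z + 2 D → E (k2 = 120 L² mol⁻² min⁻¹, Ea2 = 55.0 kJ mol⁻¹)
    Z + D ⇌ Z.D (K3 = 46 L mol⁻¹, k3 = 3.6 L mol⁻¹ min⁻¹, Ea3 = 62.0 kJ mol⁻¹, ΔH3 = 16.0 kJ mol⁻¹)
    2 Z → Z2 (k4 = 5.8 × 10⁻⁴ L mol⁻¹ min⁻¹, Ea4 = 88.0 kJ mol⁻¹)
    (constants at 70 °C)

- In Friday's flask at 20 °C, at the start, Z is used 3.0 times as fast by its loss to E as by its forward step to Z.D. So 24.8% of the first product is Z.D. This is the start split, a selectivity: the forward rate to Z.D over both forward rates together.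
- Turn D first. The rate to E carries cD squared and the rate to Z.D carries cD to the first power. So by hand, more D lowers the split.
- Turn Z next. cZ stands in both rates and cancels, so by hand the charge of Z leaves the split as it is.
- Turn the time. As cD falls, the split of new product climbs. But Z.D also goes back to Z and D, and it feeds Z.Z.D, so the hand reckoning of time stops here.
- Turn the temperature. At Sunday's 70 °C the ratio of the two rates is 2.00, so the split is 33.3%, higher than Friday's. But in Sunday's flask, at the charged cZ, Z.D halves through Z.Z.D in 10.0 min, shorter than the 2.0 h run.
- So this reckoning commits to Friday's leading, near its split, with Sunday's below its own split.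
- The forecast also names Friday's: 20% for Saturday's, 2% for Sunday's, 38% for Friday's. Its ground is that “the cold flask keeps the largest share”. Its Friday's figure stands above the split.
- The simulation gives Friday's as leader at 31.9%, with 15.6% for Saturday's and 0.942% for Sunday's. The forecast's Friday's figure is 6.1 percentage points too high.
- Moved alone, up or down by the same factor, the settings of Friday's flask rank D (4.9 points), then Z (1.4 points), then time (1.4 points). The temperature was not among them.
- Sunday's start split stands above Friday's, yet Sunday's reading stands below Friday's. Part of that gap of 31 points is what the temperature does to the loss of Z + Z.D to Z.Z.D: with that effect taken away, the gap between Sunday's and Friday's is 15 points.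
- Now take the neighbour: Friday's flask with 0.024 M of D. The ratio scales with cD, so the split is 45.1%, above Friday's. The simulation gives 49.4%.

The numbers were drawn at random within sensible limits; the result is computed.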